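**Quench share.** 20.0% of the free monomer charged is my first ledger entry for the violet flask: this quench share is the protic impurity charged over the free monomer charged. It counts each protic impurity as taking one free monomer, and the impurity, charged at less than the monomer, is the limiting reagent of the quench.

common to all: free monomer 0.020 M; initiator 50 µM

| flask | protic impurity | radical scavenger | remark | time |
|---|---|---|---|---|
| violet | 4 mM | 14 µM | the very flask that is asked about, followed so far |  |
| green | 4 mM | 21 µM | run made earlier |  |
| flask | 4.00 mM | 14 µM |  | 40 h |

- violet (time / h: monomer in chains / %, quenched substrate / %): 5.00: 31, 14; 10.0: 51, 19; 15.0: 70, 20; 20.0: 77, 18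
- green (time / h: monomer in chains / %, quenched substrate / %): 5.00: 22, 19; 15.0: 65, 23; 25.0: 71, 20; 40.0: 73, 21

(standard deviation of a reading: 2 percentage points)

1. concentration of monomer in chains at 40 h, in M
2. concentration of quenched substrate at 40 h, in M

**Early entry.** From 5.00 h to 20.0 h the violet run gains 46 percentage points in chains, more than the 4 points it gains in quenched substrate. The last quenched readings, 18% in violet and 21% in green, lie around the share.

**Closing books.** The ledger leaves 80.0% for chains and free monomer together, and the violet run reads 77% in chains at 20.0 h. I book the midpoint, 78.5% in chains, which with the share leaves 1.50% free at 40 h: 0.0157 M in chains and 0.00400 M quenched.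

**Forecast, result.** The forecast gives 0.0153 M and 0.004 M, holding that “quenching stops once the impurity is used up”; the flask gives 0.0156 M and 0.00400 M.

    free monomer + growing radical → monomer in chains + growing radical, rate k1*[growing radical]*[free monomer] (k = 10700 L mol⁻¹ s⁻¹)
    growing radical + radical scavenger → ended chains (k = 7.22 × 10⁸ L mol⁻¹ s⁻¹)
    2 growing radical → dead chain (k = 4.20 × 10⁷ L mol⁻¹ s⁻¹)
    free monomer + initiating radical → growing radical + monomer in chains (k = 1.39 × 10⁵ L mol⁻¹ s⁻¹)
    initiator → 2 initiating radical (k = 0.0762 h⁻¹)
    protic impurity + free monomer → quenched substrate (k = 318 L mol⁻¹ h⁻¹)

**What ran.** In the violet flask the quench ran while protic impurity was there: by 4.00 h it had 100% of its turnover up to 40 h behind it, protic impurity stood at 0% of its own charge, and quenched substrate stood at 20.0%, the quench share 20.0%. Growth then had 30% behind it and ran on while initiator fell to 4.75% of its own charge by 40.0 h, when chains held 77.9% and free monomer 2.11%. The neighbour charged with 0.010 M of protic impurity has a quench share of 50.0% and ends with 50.0% quenched, 48.7% in chains and 1.3% free.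

(The earlier runs and the new flask were computed for an exercise, and the scatter is random.)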